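**Plan**

1. Retrosynthesis: the three phenols are masked as methyl ethers. The macrocycle is opened at the C(sp3)–C(sp3) bond between the benzylic carbon on ring B (the 1,4-bridged ring with two oxygens flanking the ether oxygen) and its neighbour in the (CH2)12 bridge. The aryl–CH2 bond at ring A (the 1,3-bridged ring) and then the diaryl ether C–O bond are cut next, leading to syringaldehyde, 3,5-dibromoanisole and 11-bromoundec-1-ene.
2. Forward order: an Ullmann coupling joins rings A and B, a Negishi coupling attaches the undec-10-enyl chain to ring A, the formyl group is turned into a benzylic chloride, and a one-pot hydroboration / alkyl–alkyl Suzuki–Miyaura coupling closes the 20-membered ring directly at its final oxidation level. BBr3 then frees the three phenols.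
3. Enabling feature: the bridge carbon on ring B is benzylic and para to the ether oxygen of a syringyl unit, so it can be the formyl carbon of syringaldehyde and later a benzyl–palladium centre without beta-hydrogens. The bridge is unbranched, so its far end can be a terminal alkene that 9-BBN borylates at the last carbon. The ring (meta-linked ring A, para-linked ring B, one ether oxygen, twelve CH2) is unstrained.
4. Stereochemistry: the target has no stereocentre and no stereogenic double bond, so nothing has to be controlled.

Key step: step 5

**Route**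

Step 1
Reactants: 1 4-hydroxy-3,5-dimethoxybenzaldehyde (syringaldehyde); 2 1,3-dibromo-5-methoxybenzene (3,5-dibromoanisole)
Product: 3 4-(3-bromo-5-methoxyphenoxy)-3,5-dimethoxybenzaldehyde
Conditions: 2 (3 equiv), CuI (10 mol %), picolinic acid (20 mol %), K3PO4, DMSO, 90 °C
Reagents that add atoms: none
Why: Copper-catalysed Ullmann-type diaryl ether synthesis with a picolinate ligand, a system suited to ortho,ortho-disubstituted phenols; the non-enolisable aldehyde is inert and the excess of 2 should hold the coupling at the mono-ether stage.

Step 2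
Reactants: 3 4-(3-bromo-5-methoxyphenoxy)-3,5-dimethoxybenzaldehyde; 4 11-bromoundec-1-ene
Product: 6 3,5-dimethoxy-4-[3-methoxy-5-(undec-10-en-1-yl)phenoxy]benzaldehyde, via undec-10-en-1-ylzinc bromide 5 (not isolated)
Conditions: 4, Zn dust, I2 (5 mol %), DMA, 80 °C; then 3, Pd(dppf)Cl2 (3 mol %), DMA/THF, 50 °C
Reagents that add atoms: none
Why: Negishi coupling, in which the primary alkylzinc bromide from direct zinc insertion into 4 should transmetalate to the arylpalladium bromide from 3 much faster than it adds to the aldehyde, while the dppf ligand suppresses beta-hydride elimination and chain walking.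

Step 3
Reactants: 6 3,5-dimethoxy-4-[3-methoxy-5-(undec-10-en-1-yl)phenoxy]benzaldehyde
Product: 7 {3,5-dimethoxy-4-[3-methoxy-5-(undec-10-en-1-yl)phenoxy]phenyl}methanol
Conditions: NaBH4, MeOH/THF, 0 °C
Reagents that add atoms: none
Why: Borohydride reduction of an aryl aldehyde to the benzylic alcohol, which leaves the terminal alkene and the aryl ethers untouched.

Step 4
Reactants: 7 {3,5-dimethoxy-4-[3-methoxy-5-(undec-10-en-1-yl)phenoxy]phenyl}methanol
Product: 8 5-(chloromethyl)-1,3-dimethoxy-2-[3-methoxy-5-(undec-10-en-1-yl)phenoxy]benzene
Conditions: SOCl2, CH2Cl2, 0 °C to rt; crude product used directly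
Reagents that add atoms: thionyl chloride, O=S(Cl)Cl
Why: Chlorodehydroxylation through the chlorosulfite, which is facile for an electron-rich benzylic alcohol, while the unactivated terminal alkene should not add HCl at this temperature.

Step 5
Reactants: 8 5-(chloromethyl)-1,3-dimethoxy-2-[3-methoxy-5-(undec-10-en-1-yl)phenoxy]benzene
Product: 10 1(5),3(2),3(6)-trimethoxy-2-oxa-1(1,3),3(1,4)-dibenzenacyclopentadecaphane (tri-O-methyl ether of the target), via B-alkyl-9-borabicyclononane adduct 9 (not isolated)
Conditions: 9-BBN (1.3 equiv), THF, 0 °C to rt; then syringe-pump addition to Pd(OAc)2 (10 mol %), PCy3 (20 mol %), K3PO4·H2O, THF, 40 °C, about 1 mM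
Reagents that add atoms: none
Why: Proposed new method: 9-BBN adds to the terminal alkene of 8 at the chain end (anti-Markovnikov) and ignores the benzylic chloride; zerovalent palladium then inserts into the benzylic C–Cl bond to give a π-benzylpalladium chloride, the phosphate-activated borate at the other end of the same molecule transfers its primary alkyl group, and reductive elimination joins the benzylic carbon of ring B to the terminal chain carbon. The closest known reaction types are the B-alkyl Suzuki–Miyaura macrocyclisation (known with alkenyl and aryl halides) and the intermolecular alkyl–alkyl Suzuki–Miyaura coupling of primary alkyl halides with B-alkyl-9-BBN reagents under Pd/PCy3 catalysis; new here is a benzylic chloride used in the ring-closing mode. The 20-membered ring closes by intramolecular transmetalation to a 21-membered palladacycle followed by C–C reductive elimination, both joined carbons ending up in the ring, and slow addition to high dilution should favour it over oligomerisation. No stereocentre or double bond is formed. The step needs regioselective borylation, transfer of the primary alkyl group only, and reductive elimination ahead of beta-hydride elimination; the monosubstituted alkene, the reluctance of the secondary bicyclooctyl B–C bonds of 9-BBN to transmetalate, the lack of beta-hydrogens on the benzyl partner and the bulky electron-rich PCy3 ligand should secure these.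

Step 6
Reactants: 10 1(5),3(2),3(6)-trimethoxy-2-oxa-1(1,3),3(1,4)-dibenzenacyclopentadecaphane
Product: 11 2-oxa-1(1,3),3(1,4)-dibenzenacyclopentadecaphane-1(5),3(2),3(6)-triol (target)
Conditions: BBr3 (6 equiv), CH2Cl2, −78 °C to rt; then H2O
Reagents that add atoms: none
Why: Lewis-acid cleavage of the three aryl methyl ethers with BBr3 by bromide attack at the methyl groups; the diaryl ether, bound to sp2 carbon on both sides, should not be cleaved.

**Compound list**

1 | 4-hydroxy-3,5-dimethoxybenzaldehyde (syringaldehyde) | O=Cc1cc(OC)c(O)c(OC)c1 | starting material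
2 | 1,3-dibromo-5-methoxybenzene (3,5-dibromoanisole) | COc1cc(Br)cc(Br)c1 | starting material
3 | 4-(3-bromo-5-methoxyphenoxy)-3,5-dimethoxybenzaldehyde | O=Cc1cc(OC)c(Oc2cc(Br)cc(OC)c2)c(OC)c1 | intermediate
4 | 11-bromoundec-1-ene | C=CCCCCCCCCCBr | starting material
5 | undec-10-en-1-ylzinc bromide | C=CCCCCCCCCC[Zn]Br | intermediate
6 | 3,5-dimethoxy-4-[3-methoxy-5-(undec-10-en-1-yl)phenoxy]benzaldehyde | O=Cc1cc(OC)c(Oc2cc(CCCCCCCCCC=C)cc(OC)c2)c(OC)c1 | intermediate
7 | {3,5-dimethoxy-4-[3-methoxy-5-(undec-10-en-1-yl)phenoxy]phenyl}methanol | OCc1cc(OC)c(Oc2cc(CCCCCCCCCC=C)cc(OC)c2)c(OC)c1 | intermediate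
8 | 5-(chloromethyl)-1,3-dimethoxy-2-[3-methoxy-5-(undec-10-en-1-yl)phenoxy]benzene | ClCc1cc(OC)c(Oc2cc(CCCCCCCCCC=C)cc(OC)c2)c(OC)c1 | intermediate
9 | 9-(11-{3-[4-(chloromethyl)-2,6-dimethoxyphenoxy]-5-methoxyphenyl}undecyl)-9-borabicyclo[3.3.1]nonane | ClCc1cc(OC)c(Oc2cc(CCCCCCCCCCCB3C4CCCC3CCC4)cc(OC)c2)c(OC)c1 | intermediate
10 | 1(5),3(2),3(6)-trimethoxy-2-oxa-1(1,3),3(1,4)-dibenzenacyclopentadecaphane (ring A: 5-methoxy-1,3-phenylene; ring B: 2,6-dimethoxy-1,4-phenylene bound to the ether oxygen at C1; (CH2)12 bridge) | COc1cc2cc(c1)Oc1c(OC)cc(cc1OC)CCCCCCCCCCCC2 | intermediate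
11 | 2-oxa-1(1,3),3(1,4)-dibenzenacyclopentadecaphane-1(5),3(2),3(6)-triol (ring A: 5-hydroxy-1,3-phenylene; ring B: 2,6-dihydroxy-1,4-phenylene; (CH2)12 bridge) | Oc1cc2cc(c1)Oc1c(O)cc(cc1O)CCCCCCCCCCCC2 | target

**Summary**

Total step count: 6. Longest linear sequence: 6 steps (1 and 2 to 11; 4 enters in step 2).

**Steps most likely to fail**

Step 5 (Proposed new method). Intermolecular coupling could outrun ring closure and give oligomers. The benzylic chloride could be solvolysed by the basic medium before oxidative addition. Beta-hydride elimination from the alkylpalladium intermediate could reduce the benzylic position instead of coupling it. The fallback uses known chemistry; it sets out from 3 and 4 and comes back at 10. Hydroboration of 4 with 9-BBN in THF gives 9-(11-bromoundecyl)-9-borabicyclo[3.3.1]nonane F1. B-alkyl Suzuki–Miyaura coupling of F1 with 3 (Pd(dppf)Cl2, K3PO4, THF/DMF/H2O, 50 °C; the primary alkyl bromide is inert to this catalyst) gives 4-[3-(11-bromoundecyl)-5-methoxyphenoxy]-3,5-dimethoxybenzaldehyde F2. PPh3 in MeCN at reflux gives {11-[3-(4-formyl-2,6-dimethoxyphenoxy)-5-methoxyphenyl]undecyl}triphenylphosphonium bromide F3. Slow addition of F3 to KOtBu in THF at high dilution closes the ring between the same two carbons by an intramolecular Wittig reaction, a macrocyclisation well established for diaryl ether cyclophanes. It should give (Z)-1(5),3(2),3(6)-trimethoxy-2-oxa-1(1,3),3(1,4)-dibenzenacyclopentadecaphan-4-ene F4, whose geometry is of no consequence. H2 with Pd/C in EtOAc then gives 10.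

Step 1. C–O bond formation may be slow because the phenoxide is flanked by two methoxy groups and deactivated by the para-formyl group, so that double arylation of the dibromide or hydrodebromination competes. The fallback sets out from 2 and comes back at 3. Mono bromine–lithium exchange of 2 (n-BuLi, Et2O, −78 °C), B(OiPr)3 and aqueous HCl give (3-bromo-5-methoxyphenyl)boronic acid F5. Chan–Lam–Evans coupling of F5 with 1 (Cu(OAc)2, pyridine, 4 Å molecular sieves, CH2Cl2, air, rt) then forms the ether oxidatively at room temperature and gives 3.

Step 2. Zinc insertion may be incomplete, the organozinc may add to the aldehyde, or the double bond may migrate along the chain through a palladium hydride. The fallback inverts the order of the two couplings so that no organometallic meets the aldehyde; it sets out from 2 and comes back at 6. Bromine–magnesium exchange of 2 (i-PrMgCl·LiCl, THF, 0 °C to rt) gives (3-bromo-5-methoxyphenyl)magnesium chloride F6. Copper-catalysed alkylation of F6 with 4 (Li2CuCl4 cat., THF/NMP, 0 °C to rt) gives 1-bromo-3-methoxy-5-(undec-10-en-1-yl)benzene F7. Ullmann coupling of F7 with an excess of 1 under the conditions of step 1 gives 6.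

**Further compounds**

F1 | step 5 | 9-(11-bromoundecyl)-9-borabicyclo[3.3.1]nonane | BrCCCCCCCCCCCB1C2CCCC1CCC2
F2 | step 5 | 4-[3-(11-bromoundecyl)-5-methoxyphenoxy]-3,5-dimethoxybenzaldehyde | O=Cc1cc(OC)c(Oc2cc(CCCCCCCCCCCBr)cc(OC)c2)c(OC)c1
F3 | step 5 | {11-[3-(4-formyl-2,6-dimethoxyphenoxy)-5-methoxyphenyl]undecyl}triphenylphosphonium bromide | [Br-].O=Cc1cc(OC)c(Oc2cc(CCCCCCCCCCC[P+](c3ccccc3)(c3ccccc3)c3ccccc3)cc(OC)c2)c(OC)c1
F4 | step 5 | (Z)-1(5),3(2),3(6)-trimethoxy-2-oxa-1(1,3),3(1,4)-dibenzenacyclopentadecaphan-4-ene | COc1cc2cc(c1)Oc1c(OC)cc(cc1OC)/C=C\CCCCCCCCCC2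
F5 | step 1 | (3-bromo-5-methoxyphenyl)boronic acid | COc1cc(Br)cc(B(O)O)c1
F6 | step 2 | (3-bromo-5-methoxyphenyl)magnesium chloride | COc1cc(Br)cc([Mg]Cl)c1
F7 | step 2 | 1-bromo-3-methoxy-5-(undec-10-en-1-yl)benzene | COc1cc(Br)cc(CCCCCCCCCC=C)c1
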